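**Assumption:** the target has no stereocentre and no E/Z isomerism (each prenyl alkene carries two identical methyls), so "single enantiomer" is taken to mean the achiral compound exactly as drawn.

## Retrosynthetic overview

1. The usual plan, C-prenylating phloroacetophenone (or kaempferol) with prenyl bromide before or after flavonol formation, is set aside. Both prenyl groups are made last, on the intact flavonol.
2. 13 ⇐ 12 (MOM removal) ⇐ 9 by twofold olefin cross-metathesis of two C-allyl groups with 2-methyl-2-butene.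
3. 9 ⇐ 6 by the key step: a twofold, regioconvergent aromatic Claisen rearrangement that moves the two O-allyl groups, which protected ring A during assembly, onto C6 and C8.
4. 6 ⇐ 4 (Algar–Flynn–Oyamada closure of ring C) ⇐ 2 + 3 (Claisen–Schmidt) ⇐ 1 (bis-O-allylation).
5. Ring order: rings A and B are bought (1 and 3); ring C is the only ring formed (step 3).

## Route

**Step 1**
Reactants: 1 phloroacetophenone (2',4',6'-trihydroxyacetophenone)
Product: 2 bis-allyl ether 1-[2,4-bis(allyloxy)-6-hydroxyphenyl]ethan-1-one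
Conditions: allyl bromide (2.2 equiv), K2CO3 (2.5 equiv), acetone, reflux, 8 h
Reagents that add atoms: allyl bromide, C=CCBr
Why: Williamson ether synthesis in which the 4-OH and one of the two equivalent ortho-OH groups are alkylated while the remaining ortho-OH, held in a strong hydrogen bond to the acetyl carbonyl, reacts much more slowly, so the 2,4-bis-ether is the major product.

**Step 2**
Reactants: 2 bis-allyl ether 1-[2,4-bis(allyloxy)-6-hydroxyphenyl]ethan-1-one; 3 4-(methoxymethoxy)benzaldehyde
Product: 4 chalcone (E)-1-[2,4-bis(allyloxy)-6-hydroxyphenyl]-3-[4-(methoxymethoxy)phenyl]prop-2-en-1-one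
Conditions: KOH (50% aq, 8 equiv), EtOH, rt, 36 h; then 1 M HCl (0 °C) to pH 5
Reagents that add atoms: none
Why: Claisen–Schmidt (crossed aldol) condensation in which the methyl ketone enolate adds to the non-enolisable aldehyde and E1cB dehydration gives the conjugated E-enone as the thermodynamic alkene, the allyl ethers and the MOM acetal being inert to aqueous base.

**Step 3**
Reactants: 4 chalcone (E)-1-[2,4-bis(allyloxy)-6-hydroxyphenyl]-3-[4-(methoxymethoxy)phenyl]prop-2-en-1-one
Product: 6 flavonol 5,7-bis(allyloxy)-3-hydroxy-2-[4-(methoxymethoxy)phenyl]-4H-chromen-4-one, via trans-dihydroflavonol 5 (not isolated)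
Conditions: H2O2 (30% aq, 6 equiv), NaOH (2 M aq, 4 equiv), MeOH, 0 °C → rt, 12 h; then 1 M HCl (0 °C) to pH 5
Reagents that add atoms: hydrogen peroxide, OO
Why: Algar–Flynn–Oyamada reaction in which hydroperoxide oxidises the enone, the 2'-phenoxide closes ring C at the β-carbon (6-endo) to the trans-dihydroflavonol 5, and more H2O2 dehydrogenates 5 in situ to the flavonol (erasing its two transient stereocentres), while alkaline H2O2 leaves the isolated terminal alkenes untouched and the low temperature disfavours the competing aurone closure.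

**Step 4**
Reactants: 6 flavonol 5,7-bis(allyloxy)-3-hydroxy-2-[4-(methoxymethoxy)phenyl]-4H-chromen-4-one
Product: 9 diallyl flavonol 6,8-diallyl-3,5,7-trihydroxy-2-[4-(methoxymethoxy)phenyl]-4H-chromen-4-one, via 8-allyl-5-allyloxy mono-Claisen phenol 7 (not isolated), via 6-allyl-7-allyloxy mono-Claisen phenol 8 (not isolated)
Conditions: PhNEt2 (degassed), 200 °C, sealed tube, Ar, 5 h
Reagents that add atoms: none
Why: Twofold aromatic Claisen rearrangement ([3,3]-sigmatropic shift, then tautomerisation to the phenol) that is regioconvergent because C6 and C8 are the only free positions on ring A and an unsubstituted allyl group is unchanged by any [3,3] or follow-up Cope shift, so every order of events (through 7 or 8) ends at the 6,8-diallyl compound, with the MOM ether and the flavonol stable in the hot amine solvent.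

**Step 5**
Reactants: 9 diallyl flavonol 6,8-diallyl-3,5,7-trihydroxy-2-[4-(methoxymethoxy)phenyl]-4H-chromen-4-one
Product: 12 diprenyl flavonol MOM ether 3,5,7-trihydroxy-2-[4-(methoxymethoxy)phenyl]-6,8-bis(3-methylbut-2-en-1-yl)-4H-chromen-4-one, via 6-allyl-8-prenyl flavonol 10 (not isolated), via 8-allyl-6-prenyl flavonol 11 (not isolated)
Conditions: 2-methyl-2-butene (40 equiv), second-generation Grubbs catalyst RuCl2(=CHPh)(H2IMes)(PCy3) (2 × 5 mol %), CH2Cl2, 40 °C, sealed, 12 h
Reagents that add atoms: 2-methyl-2-butene, CC=C(C)C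
Why: Twofold olefin cross-metathesis in which each terminal allyl alkene exchanges its =CH2 end for the isopropylidene of 2-methyl-2-butene (the large excess suppresses homodimerisation and propene escapes), a reaction that works well on free ortho-allylphenols, and the trisubstituted prenyl alkenes formed are too hindered to react further and have no E/Z issue.

**Step 6**
Reactants: 12 diprenyl flavonol MOM ether 3,5,7-trihydroxy-2-[4-(methoxymethoxy)phenyl]-6,8-bis(3-methylbut-2-en-1-yl)-4H-chromen-4-one
Product: 13 6,8-diprenylkaempferol (3,5,7-trihydroxy-2-(4-hydroxyphenyl)-6,8-bis(3-methylbut-2-en-1-yl)-4H-chromen-4-one)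
Conditions: 3 M aq HCl–MeOH (1:10), 50 °C, 1.5 h
Reagents that add atoms: none
Why: Acid-catalysed acetal cleavage (MOM deprotection) in which the MOM ether ionises through an oxocarbenium ion in dilute methanolic HCl much faster than the trisubstituted prenyl alkenes are protonated, so the 4'-phenol is released without chroman formation and no stereocentre is involved.

## Compound list

1 | phloroacetophenone (2',4',6'-trihydroxyacetophenone) | CC(=O)c1c(O)cc(O)cc1O | starting material
2 | 1-[2,4-bis(allyloxy)-6-hydroxyphenyl]ethan-1-one | CC(=O)c1c(O)cc(OCC=C)cc1OCC=C | intermediate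
3 | 4-(methoxymethoxy)benzaldehyde | COCOc1ccc(C=O)cc1 | starting material
4 | (E)-1-[2,4-bis(allyloxy)-6-hydroxyphenyl]-3-[4-(methoxymethoxy)phenyl]prop-2-en-1-one | COCOc1ccc(/C=C/C(=O)c2c(O)cc(OCC=C)cc2OCC=C)cc1 | intermediate
5 | trans-dihydroflavonol, (2R*,3R*)-5,7-bis(allyloxy)-3-hydroxy-2-[4-(methoxymethoxy)phenyl]chroman-4-one (racemic, one enantiomer drawn; not isolated) | COCOc1ccc(cc1)[C@@H]2[C@H](C(=O)c3c(OCC=C)cc(OCC=C)cc3O2)O | intermediate
6 | 5,7-bis(allyloxy)-3-hydroxy-2-[4-(methoxymethoxy)phenyl]-4H-chromen-4-one | COCOc1ccc(cc1)-c1oc2cc(OCC=C)cc(OCC=C)c2c(=O)c1O | intermediate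
7 | 8-allyl-5-(allyloxy)-3,7-dihydroxy-2-[4-(methoxymethoxy)phenyl]-4H-chromen-4-one (not isolated) | COCOc1ccc(cc1)-c1oc2c(CC=C)c(O)cc(OCC=C)c2c(=O)c1O | intermediate
8 | 6-allyl-7-(allyloxy)-3,5-dihydroxy-2-[4-(methoxymethoxy)phenyl]-4H-chromen-4-one (not isolated) | COCOc1ccc(cc1)-c1oc2cc(OCC=C)c(CC=C)c(O)c2c(=O)c1O | intermediate
9 | 6,8-diallyl-3,5,7-trihydroxy-2-[4-(methoxymethoxy)phenyl]-4H-chromen-4-one | COCOc1ccc(cc1)-c1oc2c(CC=C)c(O)c(CC=C)c(O)c2c(=O)c1O | intermediate
10 | 6-allyl-3,5,7-trihydroxy-2-[4-(methoxymethoxy)phenyl]-8-(3-methylbut-2-en-1-yl)-4H-chromen-4-one (not isolated) | COCOc1ccc(cc1)-c1oc2c(CC=C(C)C)c(O)c(CC=C)c(O)c2c(=O)c1O | intermediate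
11 | 8-allyl-3,5,7-trihydroxy-2-[4-(methoxymethoxy)phenyl]-6-(3-methylbut-2-en-1-yl)-4H-chromen-4-one (not isolated) | COCOc1ccc(cc1)-c1oc2c(CC=C)c(O)c(CC=C(C)C)c(O)c2c(=O)c1O | intermediate
12 | 3,5,7-trihydroxy-2-[4-(methoxymethoxy)phenyl]-6,8-bis(3-methylbut-2-en-1-yl)-4H-chromen-4-one | COCOc1ccc(cc1)-c1oc2c(CC=C(C)C)c(O)c(CC=C(C)C)c(O)c2c(=O)c1O | intermediate
13 | 6,8-diprenylkaempferol | CC(C)=CCc1c(O)c(CC=C(C)C)c2oc(-c3ccc(O)cc3)c(O)c(=O)c2c1O | target

## Step count and risks

Total step count: 6. Longest linear sequence: 6 steps (1 → 13; aldehyde 3 is bought).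

**Step 3 (Algar–Flynn–Oyamada).** Chalcones with a 6'-alkoxy group can divert to aurones through 5-exo closure. The fallback sets out from 4 and comes back at 6, building the flavone first and oxidising C3 afterwards. Chalcone 4 is cyclised by oxa-Michael addition (NaOAc, EtOH, reflux) to the racemic flavanone 5,7-bis(allyloxy)-2-[4-(methoxymethoxy)phenyl]chroman-4-one F1. DDQ (dioxane, reflux) dehydrogenates it to the flavone 5,7-bis(allyloxy)-2-[4-(methoxymethoxy)phenyl]-4H-chromen-4-one F2. C3 lithiation with LiN(iPr)2 (THF, −78 °C) and trapping with B(OMe)3 gives the dimethyl [5,7-bis(allyloxy)-2-[4-(methoxymethoxy)phenyl]-4-oxo-4H-chromen-3-yl]boronate F3, which is oxidised in the same flask with H2O2/AcOH (0 °C) to 6.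

**Step 4 (twofold Claisen).** The second migration may stall, the ortho-allylphenols may cyclise thermally to dihydrobenzofurans, or the flavonol may degrade at 200 °C. The fallback sets out from 6 and comes back at 12 (step 5 is then not needed), replacing sigmatropic transfer by cross-coupling. Both O-allyl groups are removed by zerovalent palladium (Pd(PPh3)4 cat., morpholine, THF, rt) to give 3,5,7-trihydroxy-2-[4-(methoxymethoxy)phenyl]-4H-chromen-4-one F4. N-Iodosuccinimide (2.1 equiv, DMF, 0 °C) iodinates the doubly activated C6 and C8 to give 3,5,7-trihydroxy-6,8-diiodo-2-[4-(methoxymethoxy)phenyl]-4H-chromen-4-one F5. A twofold Stille coupling with tributyl(3-methylbut-2-en-1-yl)stannane (Pd(PPh3)4, DMF, 90 °C), which couples at the unsubstituted allyl terminus, then gives 12.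

**Step 5 (twofold cross-metathesis).** Ruthenium hydride species may isomerise allyl to propenyl (leading to one-carbon-short side chains), the 3-hydroxy-4-keto unit may bind the catalyst, or the second exchange may stay incomplete. The fallback sets out from 9 and comes back at 12, building the alkene by carbonyl olefination. Lemieux–Johnson cleavage of both terminal alkenes (OsO4 cat., NaIO4, 2,6-lutidine, dioxane–H2O, rt) gives the dialdehyde 2,2'-[3,5,7-trihydroxy-2-[4-(methoxymethoxy)phenyl]-4-oxo-4H-chromene-6,8-diyl]diacetaldehyde F6, present largely as its lactols. A twofold Wittig reaction with isopropylidenetriphenylphosphorane (from isopropyltriphenylphosphonium iodide and n-BuLi, excess to absorb the three acidic OH groups, THF, −78 °C → rt) then gives 12.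

## Further compounds

F1 | step 3 | racemic 5,7-bis(allyloxy)-2-[4-(methoxymethoxy)phenyl]chroman-4-one | COCOc1ccc(cc1)C1CC(=O)c2c(OCC=C)cc(OCC=C)cc2O1
F2 | step 3 | 5,7-bis(allyloxy)-2-[4-(methoxymethoxy)phenyl]-4H-chromen-4-one | COCOc1ccc(cc1)-c1cc(=O)c2c(OCC=C)cc(OCC=C)cc2o1
F3 | step 3 | dimethyl [5,7-bis(allyloxy)-2-[4-(methoxymethoxy)phenyl]-4-oxo-4H-chromen-3-yl]boronate | COCOc1ccc(cc1)-c1oc2cc(OCC=C)cc(OCC=C)c2c(=O)c1B(OC)OC
F4 | step 4 | 3,5,7-trihydroxy-2-[4-(methoxymethoxy)phenyl]-4H-chromen-4-one | COCOc1ccc(cc1)-c1oc2cc(O)cc(O)c2c(=O)c1O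
F5 | step 4 | 3,5,7-trihydroxy-6,8-diiodo-2-[4-(methoxymethoxy)phenyl]-4H-chromen-4-one | COCOc1ccc(cc1)-c1oc2c(I)c(O)c(I)c(O)c2c(=O)c1O
F6 | step 5 | 2,2'-[3,5,7-trihydroxy-2-[4-(methoxymethoxy)phenyl]-4-oxo-4H-chromene-6,8-diyl]diacetaldehyde | COCOc1ccc(cc1)-c1oc2c(CC=O)c(O)c(CC=O)c(O)c2c(=O)c1O
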